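Two questions stand: when Z peaks in this flask, and how high.

all flasks: E 75 mM (held)
- Sunday's: D 0.15 M; run made earlier
- Monday's: D 0.60 M; run made earlier
- flask: D 0.30 M; time 3.0 d

| run | time / h | Z / % | D / % |
|---|---|---|---|
| Sunday's | 2.50 | 4.8 | 93.2 |
| Sunday's | 4.00 | 7.4 | 86.9 |
| Sunday's | 6.00 | 10.0 | 78.9 |
| Sunday's | 10.0 | 12.1 | 62.9 |
| Sunday's | 15.0 | 10.3 | 46.9 |
| Sunday's | 25.0 | 5.9 | 23.7 |
| Sunday's | 40.0 | 2.3 | 9.0 |
| Monday's | 2.50 | 3.2 | 95.5 |
| Monday's | 4.00 | 4.2 | 92.1 |
| Monday's | 6.00 | 6.8 | 87.7 |
| Monday's | 10.0 | 6.8 | 77.4 |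
| Monday's | 15.0 | 7.8 | 66.2 |
| Monday's | 25.0 | 5.7 | 47.0 |
| Monday's | 40.0 | 5.0 | 22.8 |

(readings scatter by 0.5 percentage points)

* the best time, 3.0 d at the latest, for Z
* the amount of Z, in percent of the D charged, at that time

- at the start none of Q is dissolved
- on the list of suspects stand: Q -> L; Z -> X; D + Q <-> Z; E <-> Q

Follow one molecule of D. It becomes Z by meeting Q, and Z leaves for X. The highest readings of Z are 12.1 % at 0.15 M of D and 7.8 % at 0.60 M, each with its scatter. The larger charge gives the lower percentage, as if more D were sharing the Q that dissolves.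

So try the hyperbola of an apparent Km: the peak is P divided by one plus [D]/C, with [D] the charge. The two readings give C = 0.666 M and P = 14.8 %. Call N the charge divided by C, the charge measured against the one that halves the peak percentage. For this flask N is 0.450, so I expect a peak of 10.2 %.

Is one number enough? Not for the time, since N gives a height. The highest readings stand at 10.0 h in Sunday's run and 15.0 h in Monday's. Those are scattered readings at spaced times, not the peaks themselves, so they place this flask's peak only roughly: I expect it near or between those times.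

The forecast says 9.7 % at 0.42 d, lower than my height, holding that “Q is depleted and supply-limited”.

    Q → L (k = 8.50 × 10⁻⁴ min⁻¹)
    Z → X (k = 0.00520 min⁻¹)
    D + Q ⇌ Z (K = 25.0 M⁻¹, k = 0.0260 M⁻¹ min⁻¹)
    E ⇌ Q, rate k4*(csat - [Q]) (kL = 0.00480 min⁻¹)

The flask gives 9.83 % at 0.425 d, which is 0.37 percentage points below the height from N. Z has a half-life of 0.093 d by turning into X alone, shorter than the 3.0 d allowed. At that end Z stands at 0.381 % and X at 98.5 %. With 1.2 M of D, N is 1.80 and gives 5.29 %, while that flask peaks at 4.49 %.

The earlier runs and the new flask come from a simulation with constants of no real substance; noise was put on by code.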